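**Assumption:** the carbocycle is taken to arise in the plant from an 8′–2-linked rosmarinate dimer in its 2-aryl-caffeate (salvianolic acid E type) form by C8–C7′ closure and hydrogen shift; the stereodescriptors of the given SMILES are taken literally (1S,2S, i.e. 1,2-cis; S lactate on the C3 ester, R lactate on the C1 ester).

Locants C7/C8 are the side-chain carbons of the ring A caffeate unit; C7′/C8′ are those of the unit that carries the pendant aryl.

## Retrosynthetic overview

1. Target ⇐ alcoholysis of a peri-lactone (C1 carboxyl tied to the 8-OH) by methyl (R)-danshensu; the lactone holds C1/C2 cis.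
2. Lactone ⇐ C8–C7′ closure (6π-electrocyclisation, then hydrogen shift) of a salvianolic-acid-E-type 2-aryl-caffeate triene held flat as an isoaurone; this forms the carbocycle.
3. Triene ⇐ Heck coupling of a 4-iodo-isoaurone with the acrylate of methyl (S)-danshensu (from the natural R alcohol by Mitsunobu inversion).
4. Iodo-isoaurone ⇐ Knoevenagel condensation of 7-hydroxy-4-iodobenzofuran-2(3H)-one with 3,4-dihydroxybenzaldehyde; the benzofuranone comes from 2,3-dimethoxyphenylacetic acid.
5. Ring order: temporary lactone (step 1) → dihydronaphthalene carbocycle (step 6) → lactone opened (step 7).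

## Route

**Step 1**
Reactants: 1 2,3-dimethoxyphenylacetic acid
Product: 2 7-hydroxybenzofuran-2(3H)-one
Conditions: 48% aq. HBr, AcOH, 115 °C
Reagents that add atoms: none
Why: Aryl methyl ether cleavage by HBr (SN2 of bromide on the protonated ether) is followed by acid-catalysed lactonisation, for which only the 2-OH can reach the carboxyl, so the 3-OH stays free as the later 7-OH.

**Step 2**
Reactants: 2 7-hydroxybenzofuran-2(3H)-one
Product: 3 7-hydroxy-4-iodobenzofuran-2(3H)-one
Conditions: NIS (1.05 equiv), TsOH·H2O (10 mol %), MeCN, 0 °C → rt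
Reagents that add atoms: N-iodosuccinimide, O=C1CCC(=O)N1I
Why: Electrophilic aromatic iodination with acid-activated NIS goes para to the free phenol (C4), while the weakly donating lactone oxygen and the non-enolised CH2 do not compete under acidic conditions.

**Step 3**
Reactants: 3 7-hydroxy-4-iodobenzofuran-2(3H)-one; 4 3,4-dihydroxybenzaldehyde
Product: 5 (Z)-3-(3,4-dihydroxybenzylidene)-7-hydroxy-4-iodobenzofuran-2(3H)-one
Conditions: conc. HCl (cat.), AcOH, 60 °C
Reagents that add atoms: none
Why: Acid-catalysed Knoevenagel-type aldol condensation at the activated lactone CH2 gives the isoaurone, and reversible protonation lets the alkene settle in the Z form, where the catechol ring lies syn to the lactone C=O and away from the C4 iodine.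

**Step 4**
Reactants: 6 sodium (2R)-3-(3,4-dihydroxyphenyl)-2-hydroxypropanoate
Product: 7 methyl (2R)-3-(3,4-dihydroxyphenyl)-2-hydroxypropanoate
Conditions: HCl (1.25 M in MeOH, 1.5 equiv), MeOH, rt
Reagents that add atoms: methanol, CO
Why: Fischer esterification after protonation of the carboxylate; the carbinol stereocentre is not involved and stays R.

**Step 5**
Reactants: 7 methyl (2R)-3-(3,4-dihydroxyphenyl)-2-hydroxypropanoate; 8 acrylic acid
Product: 9 methyl (2S)-2-(acryloyloxy)-3-(3,4-dihydroxyphenyl)propanoate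
Conditions: 8 (1.2 equiv), PPh3, DIAD, THF, 0 °C → rt
Reagents that add atoms: none
Why: Mitsunobu esterification, in which acrylate displaces the alkoxyphosphonium of the secondary alcohol by SN2 with inversion (R → S), the carboxylic acid (pKa about 4) reacting well ahead of the catechol OH groups (pKa about 9–10).

**Step 6**
Reactants: 5 (Z)-3-(3,4-dihydroxybenzylidene)-7-hydroxy-4-iodobenzofuran-2(3H)-one; 9 methyl (2S)-2-(acryloyloxy)-3-(3,4-dihydroxyphenyl)propanoate (0.95 equiv)
Product: 11 (2S)-3-(3,4-dihydroxyphenyl)-1-methoxy-1-oxopropan-2-yl (2aS,3S)-3-(3,4-dihydroxyphenyl)-8-hydroxy-2-oxo-2a,3-dihydro-2H-naphtho[1,8-bc]furan-4-carboxylate, via Heck triene 10 (not isolated)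
Conditions: Pd(OAc)2 (5 mol %), Bu4NCl, NaOAc, DMF, 50 °C; then AcOH (2 equiv), 110 °C, Ar; prep. HPLC (C18)
Reagents that add atoms: none
Why: Proposed new method: an E-selective Mizoroki–Heck coupling gives triene 10, whose lactone holds the arylidene coplanar with ring A next to the new C4 acrylate, so that a thermal 6π-electrocyclisation through the arene bond forms C8–C7′ (in the polar limit a 6-endo vinylogous Michael addition, pushed by the 7-OH para to the vinyl group and pulled by the arylidene lactone) and a proton shift from C8 to C2a restores the benzene ring; C2a–H enters anti to the pseudoaxial C3 aryl, and the peri-lactone also makes this cis isomer the thermodynamic one because only an axial aryl avoids A(1,2) strain with the C4 ester, whereas the absolute sense at C3 is biased only by the (S)-lactate ester on C8, so a modest ratio (about 1:1 to 2:1) is expected and the (2aS,3S) lactone is separated from its (2aR,3R) diastereomer by HPLC; the closest known reactions are the domino Heck/6π-electrocyclisation of hexatrienes and the thermal ortho-divinylbenzene to 1,2-dihydronaphthalene rearrangement.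

**Step 7**
Reactants: 11 (2S)-3-(3,4-dihydroxyphenyl)-1-methoxy-1-oxopropan-2-yl (2aS,3S)-3-(3,4-dihydroxyphenyl)-8-hydroxy-2-oxo-2a,3-dihydro-2H-naphtho[1,8-bc]furan-4-carboxylate; 7 methyl (2R)-3-(3,4-dihydroxyphenyl)-2-hydroxypropanoate
Product: 12 1-[(2R)-3-(3,4-dihydroxyphenyl)-1-methoxy-1-oxopropan-2-yl] 3-[(2S)-3-(3,4-dihydroxyphenyl)-1-methoxy-1-oxopropan-2-yl] (1S,2S)-2-(3,4-dihydroxyphenyl)-7,8-dihydroxy-1,2-dihydronaphthalene-1,3-dicarboxylate
Conditions: 7 (3 equiv), DMAP (20 mol %), THF, 40 °C, Ar; AcOH quench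
Reagents that add atoms: none
Why: DMAP-catalysed nucleophilic acyl substitution (transesterification) opens the strained peri-fused aryl lactone with the secondary alcohol of 7 to the more stable alkyl ester, leaving the carbinol C–O bond of 7 untouched (R retained) and C1 in the cis configuration held by the lactone (an E1cB/ketene detour would also protonate C1 anti to the C2 aryl).

## Compound list

1 | 2,3-dimethoxyphenylacetic acid | COc1cccc(CC(=O)O)c1OC | starting material
2 | 7-hydroxybenzofuran-2(3H)-one | O=C1Cc2cccc(O)c2O1 | intermediate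
3 | 7-hydroxy-4-iodobenzofuran-2(3H)-one | O=C1Cc2c(I)ccc(O)c2O1 | intermediate
4 | 3,4-dihydroxybenzaldehyde | O=Cc1ccc(O)c(O)c1 | starting material
5 | (Z)-3-(3,4-dihydroxybenzylidene)-7-hydroxy-4-iodobenzofuran-2(3H)-one | Oc1ccc(I)c2c1OC(=O)/C2=C\c1ccc(O)c(O)c1 | intermediate
6 | sodium (2R)-3-(3,4-dihydroxyphenyl)-2-hydroxypropanoate | [Na+].[O-]C(=O)[C@H](O)Cc1ccc(O)c(O)c1 | starting material
7 | methyl (2R)-3-(3,4-dihydroxyphenyl)-2-hydroxypropanoate | COC(=O)[C@H](O)Cc1ccc(O)c(O)c1 | intermediate
8 | acrylic acid | C=CC(=O)O | starting material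
9 | methyl (2S)-2-(acryloyloxy)-3-(3,4-dihydroxyphenyl)propanoate | COC(=O)[C@H](Cc1ccc(O)c(O)c1)OC(=O)C=C | intermediate
10 | (2S)-3-(3,4-dihydroxyphenyl)-1-methoxy-1-oxopropan-2-yl (E)-3-[(3Z)-3-(3,4-dihydroxybenzylidene)-7-hydroxy-2-oxo-2,3-dihydrobenzofuran-4-yl]acrylate (Heck triene) | COC(=O)[C@H](Cc1ccc(O)c(O)c1)OC(=O)/C=C/c1ccc(O)c2OC(=O)/C(=C\c3ccc(O)c(O)c3)c12 | intermediate
11 | (2S)-3-(3,4-dihydroxyphenyl)-1-methoxy-1-oxopropan-2-yl (2aS,3S)-3-(3,4-dihydroxyphenyl)-8-hydroxy-2-oxo-2a,3-dihydro-2H-naphtho[1,8-bc]furan-4-carboxylate (cis: lactone carbonyl and 3-aryl on the same face) | COC(=O)[C@H](Cc1ccc(O)c(O)c1)OC(=O)C1=Cc2ccc(O)c3c2[C@@H](C(=O)O3)[C@H]1c1ccc(O)c(O)c1 | intermediate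
12 | 1-[(2R)-3-(3,4-dihydroxyphenyl)-1-methoxy-1-oxopropan-2-yl] 3-[(2S)-3-(3,4-dihydroxyphenyl)-1-methoxy-1-oxopropan-2-yl] (1S,2S)-2-(3,4-dihydroxyphenyl)-7,8-dihydroxy-1,2-dihydronaphthalene-1,3-dicarboxylate (CNP0237075.1) | COC(=O)[C@H](Cc1ccc(O)c(O)c1)OC(=O)C1=Cc2ccc(O)c(O)c2[C@@H](C(=O)O[C@H](Cc2ccc(O)c(O)c2)C(=O)OC)[C@H]1c1ccc(O)c(O)c1 | target

## Step count and risks

Total steps: 7. Longest linear sequence: 5 (steps 1, 2, 3, 6, 7; 1 → 2 → 3 → 5 → 11 → 12).

**Step 6 (most likely to fail).** The closure through an arene double bond is untested on a polyphenolic isoaurone. Possible failures are no closure below the decomposition temperature, Michael addition of the acidic lactone 11 to unreacted acrylate, palladium-mediated dehydrogenation to the naphthalene, and a poor or wrong-way ratio of the two cis lactones. The fallback separates coupling from closure and puts the closure under catalyst control. It sets out from 5 and 9: the Heck coupling is run at 30 °C (Pd(OAc)2, Bu4NCl, NaOAc, DMF) and triene 10 is isolated. Triene 10 is then closed at 0–25 °C with a chiral phosphoric acid, (R)- or (S)-TRIP (10 mol %, CH2Cl2/THF), which can hydrogen-bond the 7-OH at the donor end and the lactone C=O at the acceptor end and so decide the helicity of the C8–C7′ closure independently of the remote lactate. The route is rejoined at 11. This fallback makes no compound that is not already in the list (F0).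

**Step 7.** The hindered α-hydroxy ester may open the lactone slowly, the open ester may re-close, and the catechol OH groups of 7 may be acylated first. The fallback replaces acyl transfer by carboxylate alkylation with inversion. It sets out from 11 and 7. Lactone 11 is hydrolysed (NaHCO3, THF/H2O, 0 °C, then pH 3) to (1S,2S)-2-(3,4-dihydroxyphenyl)-7,8-dihydroxy-3-{[(2S)-3-(3,4-dihydroxyphenyl)-1-methoxy-1-oxopropan-2-yl]oxycarbonyl}-1,2-dihydronaphthalene-1-carboxylic acid F1. In parallel, 7 is inverted by Mitsunobu reaction with 4-nitrobenzoic acid (PPh3, DIAD, THF) to methyl (2S)-3-(3,4-dihydroxyphenyl)-2-(4-nitrobenzoyloxy)propanoate F2, which is methanolysed (K2CO3 cat., MeOH, 0 °C) to methyl (2S)-3-(3,4-dihydroxyphenyl)-2-hydroxypropanoate F3. Mitsunobu esterification of F1 with F3 (PPh3, DIAD, THF; inversion to R) gives 12, where the route is rejoined.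

**Step 5.** Triphenylphosphine can add to acrylic acid, and the activated β-aryl lactate can eliminate to the cinnamate. The fallback moves the Mitsunobu step onto a cinnamic-type acid, for which unprotected phenols are well tolerated. It sets out from 5, 8 and 7. Iodide 5 is coupled with acrylic acid 8 itself under the step 6 conditions to give rac-(2aS,3S)-3-(3,4-dihydroxyphenyl)-8-hydroxy-2-oxo-2a,3-dihydro-2H-naphtho[1,8-bc]furan-4-carboxylic acid F4 (racemic cis lactone acid). F4 is then esterified with 7 under Mitsunobu conditions (PPh3, DIAD, THF; inversion gives the S ester), and 11 is separated from its (2aR,3R) diastereomer by HPLC. The route is rejoined at 11.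

Further compounds
F0 | step 6 | none | none
F1 | step 7 | (1S,2S)-2-(3,4-dihydroxyphenyl)-7,8-dihydroxy-3-{[(2S)-3-(3,4-dihydroxyphenyl)-1-methoxy-1-oxopropan-2-yl]oxycarbonyl}-1,2-dihydronaphthalene-1-carboxylic acid | COC(=O)[C@H](Cc1ccc(O)c(O)c1)OC(=O)C1=Cc2ccc(O)c(O)c2[C@@H](C(=O)O)[C@H]1c1ccc(O)c(O)c1
F2 | step 7 | methyl (2S)-3-(3,4-dihydroxyphenyl)-2-(4-nitrobenzoyloxy)propanoate | COC(=O)[C@H](Cc1ccc(O)c(O)c1)OC(=O)c1ccc(cc1)[N+](=O)[O-]
F3 | step 7 | methyl (2S)-3-(3,4-dihydroxyphenyl)-2-hydroxypropanoate | COC(=O)[C@@H](O)Cc1ccc(O)c(O)c1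
F4 | step 5 | rac-(2aS,3S)-3-(3,4-dihydroxyphenyl)-8-hydroxy-2-oxo-2a,3-dihydro-2H-naphtho[1,8-bc]furan-4-carboxylic acid (racemate, one enantiomer drawn) | OC(=O)C1=Cc2ccc(O)c3c2[C@@H](C(=O)O3)[C@H]1c1ccc(O)c(O)c1
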